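The easy step is a subtraction. In a closed flask, whatever D has disappeared has been spent, so one fork can be followed without knowing any rate: of each spent molecule of D, what is the chance of finding it as J? That chance is the share s = c_J / (charged c_D − present c_D), the selectivity of the flask at that moment.

| flask | D | Q | temperature | remark | time |
|---|---|---|---|---|---|
| beta | 20 mM | 1.2 equiv | 75 °C | run made earlier |  |
| zeta | 20 mM | 5 equiv | 108 °C | run made earlier |  |
| north-west | 20 mM | 2.50 equiv | 90 °C |  | 10 h |
| north-east | 20 mM | 2.50 equiv |  | at 60 °C until 8.0 h, from then on at 120 °C | 10 h |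
| north | 20 mM | 2.50 equiv | 120 °C |  | 10 h |
| west | 20 mM | 2.50 equiv | 60 °C |  | 10 h |

| run | time / h | J / % | D / % |
|---|---|---|---|
| beta | 2.00 | 12.0 | 73.6 |
| beta | 3.00 | 13.7 | 64.4 |
| beta | 4.00 | 17.5 | 57.0 |
| beta | 8.00 | 24.4 | 38.7 |
| beta | 12.0 | 30.2 | 30.2 |
| beta | 20.0 | 32.5 | 18.4 |
| zeta | 0.667 | 31.7 | 4.4 |
| zeta | 1.33 | 33.6 | 0.1 |
| zeta | 2.00 | 32.9 | 0.9 |
| zeta | 2.50 | 30.9 | 0.7 |
| zeta | 3.00 | 34.2 | 0 |
| zeta | 4.00 | 32.0 | 0 |

(each reading ± 1 percentage point)

- the earlier runs were read with a standard deviation of 1 percentage point

- the best flask by amount of J, in percent of the D charged; "all alike" if 1.5 percentage points covers them all (north-west / north-east / north / west / all alike)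
- amount of J at the end, in percent of the D charged, north-west
- amount of J at the end, in percent of the D charged, north-east
- amount of J at the end, in percent of the D charged, north
- amount of J at the end, in percent of the D charged, west

In beta, at 75 °C, s reads 40.7% at 4.00 h and 39.8% at 20.0 h. In zeta, at 108 °C, D reads 0% and the last two J readings give 33.1%, which is lower. A straight line through these two readings gives 36.8% at 90 °C and, as the share of spent D found as J at 120 °C, 30.7%.

The share s holding level in beta and J holding level in zeta leave open whether a molecule's fate is sealed at its birth or whether J keeps balancing against something unseen. North-east separates the two, and this reckoning commits to the balance: whatever J stands at 60 °C takes the hot share after the change at 8.0 h. With D spent, it expects north-west near 36.8% and north-east near 30.7%, so north-west should lead.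

The forecast names north-east as best, at 39%, on the grounds “57.5% converted at 60 °C, the rest at 120 °C”. It gives north-west 37%, north 30.7% and west 29.4%. The two reckonings part on north-east.

The flasks give 36.7% in north-west, the best, then 32.2% in north-east, 30.2% in north and 31.9% in west.

    D + Q → J (k = 0.0392 M⁻¹ min⁻¹, Ea = 66.0 kJ mol⁻¹)
    D + Q → G (k = 0.00130 M⁻¹ min⁻¹, Ea = 94.0 kJ mol⁻¹)
    J ⇌ X (K = 1.20, k = 0.00526 min⁻¹, Ea = 93.0 kJ mol⁻¹, ΔH = 8.00 kJ mol⁻¹)
    (constants at 60 °C)

North-east held J at 29.6% at 8.00 h, with D at 43.1%. By 10.0 h J stood at 32.2%, 1.5 points above 30.7%, while X grew from 25.5% to 60.1%. So the reading to watch is J after the heating. Ten times the time leaves north-west at 36.8%, north-east at 32.3% and north at 30.2%; in north, J and X relax with a half-life of 0.511 min, short against 10 h. West has not come to rest: D stands at 35.9% at 10.0 h, and J reaches 44.0% at 100 h.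

The neighbour is north with 0.620 equiv of Q, and each D spent takes one Q, so Q is the limiting reagent and can pay for 62.0% of D; the share then gives J of 19.0%. The flask gives 18.7%, with D at 38% and Q at 0.015% of its charge.

The earlier runs and the new flask come from a simulation on assumed constants; scatter was added.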